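Time is what separates grey, stopped at 5.0 min, from teal, stopped at 10 min; their charges match, so I ask what time does to the excess.

| flask | left-handed substrate | right-handed substrate | gas | precatalyst | remark | time |
|---|---|---|---|---|---|---|
| gamma | 20 mM | 20 mM | 5.8 mM (held) | 0.15 mol% | run made earlier |  |
| epsilon | 20 mM | 20 mM | 5.8 mM (held) | 0.6 mol% | run made earlier |  |
| grey | 20 mM | 20 mM | 5.8 mM (held) | 0.3 mol% |  | 5.0 min |
| teal | 20 mM | 20 mM | 5.8 mM (held) | 0.3 mol% |  | 10 min |

| run | time / min | right-handed substrate / % | left-handed substrate / % | left-handed product / % |
|---|---|---|---|---|
| gamma | 0.167 | 49.9 | 49.8 | 0.8 |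
| gamma | 0.500 | 49.8 | 48.9 | 0.5 |
| gamma | 0.833 | 49.1 | 48.2 | 1.4 |
| gamma | 1.33 | 48.2 | 47.0 | 2.7 |
| gamma | 2.00 | 47.2 | 43.3 | 5.9 |
| gamma | 2.50 | 47.8 | 42.6 | 7.9 |
| gamma | 3.00 | 45.3 | 40.5 | 8.7 |
| epsilon | 0.250 | 50.0 | 49.2 | 2.1 |
| epsilon | 0.333 | 49.4 | 50.2 | 0.4 |
| epsilon | 0.500 | 49.2 | 49.4 | 0.7 |
| epsilon | 0.833 | 48.0 | 48.5 | 1.8 |
| epsilon | 1.33 | 49.3 | 46.6 | 3.3 |
| epsilon | 2.00 | 47.9 | 43.3 | 6.0 |
| epsilon | 3.00 | 46.3 | 40.8 | 8.5 |

(each reading ± 0.5 percentage points)

1. which one finishes higher in excess of right-handed substrate over left-handed substrate among what is left of the two ("neither" within 2 percentage points) (grey / teal / neither)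
2. excess of right-handed substrate over left-handed substrate among what is left of the two at the end, grey
3. excess of right-handed substrate over left-handed substrate among what is left of the two at the end, teal

- partner is single-handed; left-handed substrate and right-handed substrate are mirror images of each other, charged as a racemate, each of them at the stated concentration
- at the start none of the gas is in solution
- an excess is below zero if the other one leads
- the handed part of partner does not stay in what it makes, so the products of the two hands are mirror images too

**Pooling the runs.** Gamma and epsilon differ by a factor of 4.00 in precatalyst, yet at their last readings they hold 40.5% and 40.8% of left-handed substrate, so I pool them. The ratio of the logarithms of the shares left of each hand's own charge reads as a selectivity factor of 2.36.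

**One number.** I fold that reading into a gap share, the selectivity factor less one over the selectivity factor plus one: the difference between the hands, as a share of the whole charge, per unit of conversion. It comes to 0.405. The difference is small at first, so I compute just that correction: the excess is the gap share times conversion, divided by what is left.

**Reading it off.** Pooled conversion at the last reading is 13.5%. In proportion to time, grey reaches 22.6% and teal 45.2%. My excesses are then 11.8% for grey and 33.3% for teal, which is higher. But conversion in teal is not small, and the left-handed substrate thins faster than the right-handed one, so the gap per conversion should sag. I trust the order, and hold teal's figure as too high.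

**The forecast.** It says teal, with 11% for grey and 28% for teal, on the ground that “Conversion should be about 23% at 5 min and about 48% at 10 min”. For teal it stands below my figure.

**The flask.** The two flasks give 11.9% for grey and 27.2% for teal. In teal, the share of left-handed substrate still there, 41% of its charge, is less than the 71% of right-handed substrate. partner + left-handed substrate → left-handed product (k = 1.60 L mol⁻¹ s⁻¹); partner + right-handed substrate → right-handed product (k = 0.580 L mol⁻¹ s⁻¹); left-handed substrate + racemization catalyst ⇌ right-handed substrate + racemization catalyst, rate k3*[racemization catalyst]*[left-handed substrate] forward; the back reaction follows from the equilibrium constant (k = 51.0 L mol⁻¹ s⁻¹); partner + precatalyst → racemization catalyst + spent reagent (k = 0.0770 L mol⁻¹ s⁻¹); gas ⇌ partner, rate k5*(csat - [partner]) (kL = 0.00690 s⁻¹); partner ⇌ dormant form (K = 1.50, k = 0.00310 s⁻¹)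

A neighbour of grey, the same charge read at 8.00 min, holds 25.5% of left-handed substrate and 38.9% of right-handed substrate, so the gap share gives 22.4%, and that neighbour stands at 20.8%.

The numbers in the tables stem from a simulated flask from invented constants, noise included.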